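Numbering: ring C1 (CMe2), C2 (CHBr), C3 (alkylidene carbon), C4 (CHCl), C5 (CH2), C6 (CHCl); side chain C7 (=CH), C8 (CH2Br).
Retrosynthesis: cut C8–Br and C4–Cl together (1,4-addition of BrCl to the diene C4=C3–C7=C8). Then exchange H on C5 for SiMe3 on C8 (pentadienylsilane C5=C4–C3=C7–C8), raise one methyl on C1 to CHO, and cut C2–C3 and C1–C6 in one [4+2] retron.
Enabling feature: in the six-membered carbocycle, the sp2 ring atom C3 carries the exocyclic C3=C7 bond next to C2, and the quaternary C1 is flanked by C2–Br and C6–Cl. This is the imprint of a bromoalkene C1=C2 added across C3 and C6 of a chlorovinylallene C6=C5–C4=C3=C7, so both neopentyl carbon–halogen bonds arrive on sp2 carbons and no substitution next to C1 is needed.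
Forward: the allene arm (steps 1–5) and the bromoenal arm (steps 6–7) are joined in step 8, which builds the only ring. The helpers then leave (CHO to CH3 in steps 9–10, SiMe3 for H in step 11), and BrCl closes the route (step 12).
Stereochemistry: a Midland reduction sets one carbinol centre and anti-SN2′ substitution turns it into the allene axis. The cycloaddition (anti to CH2SiMe3, endo, cis-principle) turns the axis into C2 and C6. Chloride attack anti to both ring halogens sets C4, and the s-trans diene fixes C8 cis to C2.

Key step: step 8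

Assumption: compounds 1, 2, 8, 11 and 12 and the reagents named in the Conditions lines are taken as commercial.

Step 1
Reactants: 1 (E)-3-chloroacrylic acid; 2 bis(trimethylsilyl)acetylene
Product: 4 (E)-1-chloro-5-(trimethylsilyl)pent-1-en-4-yn-3-one, via (E)-3-chloroacryloyl chloride 3 (not isolated)
Conditions: (COCl)2, DMF (cat.), CH2Cl2, 0 °C to rt, evaporate; then 2, AlCl3, CH2Cl2, 0 °C
Reagents that add atoms: oxalyl chloride, ClC(=O)C(=O)Cl (supplies only the acyl chlorine of 3)
Why: Acid chloride formation followed by Friedel–Crafts-type ipso-acylation of the alkynylsilane (β-silicon-stabilised vinyl cation, loss of Me3SiCl) should stop at the mono-acylated ynone because the product alkyne is deactivated, and the (E)-chloroalkene is not involved.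

Step 2
Reactants: 4 (E)-1-chloro-5-(trimethylsilyl)pent-1-en-4-yn-3-one
Product: 5 (1E,3R)-1-chloro-5-(trimethylsilyl)pent-1-en-4-yn-3-ol
Conditions: (R)-Alpine-Borane (B-isopinocampheyl-9-BBN from (+)-α-pinene), THF, 0 °C to rt; CH3CHO; then HOCH2CH2NH2, Et2O, 0 °C
Reagents that add atoms: none
Why: Midland reduction, in which the pinanyl β-hydrogen is delivered through a boat-like six-membered transition state with the slim alkynyl group next to the pinane methyl group, so the (R)-reagent should set the (R)-carbinol while the chloroalkene stays untouched.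

Step 3
Reactants: 5 (1E,3R)-1-chloro-5-(trimethylsilyl)pent-1-en-4-yn-3-ol
Product: 6 (1E,3R)-1-chloropent-1-en-4-yn-3-ol
Conditions: K2CO3 (cat.), MeOH, 0 °C
Reagents that add atoms: none
Why: Base-catalysed methanolysis of the alkynyl C–Si bond (protiodesilylation) frees the terminal alkyne needed in step 5 without touching the carbinol centre or the vinyl chloride.

Step 4
Reactants: 6 (1E,3R)-1-chloropent-1-en-4-yn-3-ol
Product: 7 (1E,3R)-1-chloropent-1-en-4-yn-3-yl methanesulfonate
Conditions: MsCl, Et3N, CH2Cl2, −78 to −40 °C; cold aqueous work-up, used crude at once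
Reagents that add atoms: methanesulfonyl chloride, CS(=O)(=O)Cl
Why: Mesylation through sulfene changes only the O–H bond, so the configuration at C4 is retained, and the low temperature keeps the doubly activated ester from ionising.

Step 5
Reactants: 7 (1E,3R)-1-chloropent-1-en-4-yn-3-yl methanesulfonate; 8 (trimethylsilyl)methylmagnesium chloride
Product: 10 (Sa,5E)-(6-chlorohexa-2,3,5-trien-1-yl)trimethylsilane, via (trimethylsilyl)methylcopper 9 (not isolated)
Conditions: 8, CuBr·SMe2, LiBr, THF, −60 °C; then 7, −78 to −40 °C
Reagents that add atoms: none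
Why: Anti-selective SN2′ (1,3-) substitution of a propargylic sulfonate by an organocopper reagent, in which 9 attacks the alkyne terminus C7 on the face opposite to the leaving mesylate on C4, so the (R) centre is translated into the (Sa) allene axis, and the alkyne reacts in preference to the chlorine-bearing alkene terminus.

Step 6
Reactants: 11 propargyl alcohol; 12 methylmagnesium bromide
Product: 14 (Z)-3-bromo-2-methylprop-2-en-1-ol, via bromomagnesium (Z)-3-(bromomagnesio)-2-methylprop-2-en-1-olate 13 (not isolated)
Conditions: 12 (2.2 equiv), CuI (10 mol %), THF/Et2O, −10 °C to rt; then NBS, −78 to 0 °C; aqueous work-up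
Reagents that add atoms: N-bromosuccinimide, O=C1CCC(=O)N1Br
Why: Copper-catalysed, alkoxide-directed anti-carbomagnesiation of propargyl alcohol puts methyl on the internal and magnesium on the terminal carbon in a five-membered chelate, and bromination of the C–Mg bond with retention fixes Br cis to CH2OH.

Step 7
Reactants: 14 (Z)-3-bromo-2-methylprop-2-en-1-ol
Product: 15 (Z)-3-bromo-2-methylprop-2-enal
Conditions: MnO2, CH2Cl2, rt, dark
Reagents that add atoms: none
Why: Heterogeneous MnO2 oxidation of an allylic alcohol runs under neutral conditions, which should keep the (Z)-β-bromoenal from isomerising.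

Step 8
Reactants: 10 (Sa,5E)-(6-chlorohexa-2,3,5-trien-1-yl)trimethylsilane; 15 (Z)-3-bromo-2-methylprop-2-enal
Product: 16 (1S,2S,5E,6R)-6-bromo-2-chloro-1-methyl-5-[2-(trimethylsilyl)ethylidene]cyclohex-3-ene-1-carbaldehyde
Conditions: 15 (2 equiv), BHT (cat.), CH2Cl2, 1.2 GPa, 25 °C
Reagents that add atoms: none
Why: This is a concerted but asynchronous [4+2] cycloaddition (Diels–Alder reaction of a vinylallene with an enal, a known diene class that reaches the s-cis form easily because the sp carbon C3 has no inside substituent): the π bonds C6=C5 and C4=C3 of 10 add suprafacially to C1=C2 of 15, forming C3–C2 and C6–C1 together and leaving C4=C5 and the exocyclic C3=C7. The only ring, the six-membered carbocycle, is closed by this intermolecular suprafacial-suprafacial addition, so no separate cyclisation mode has to compete. Regiochemistry: the electrophilic β-carbon C2 bonds ahead of C1 to the unhindered and most nucleophilic sp carbon C3, and the charge that builds up on C4–C6 is stabilised by the chlorine on C6 (ortho rule), which places the formyl-bearing C1 next to C6. Stereochemistry: the (E)-chloroalkene holds Cl outside, the (Z)-enal keeps Br and CHO cis, and the endo mode (secondary overlap of CHO, smaller activation volume under pressure) puts both under the diene, so Br on C2, CHO on C1 and Cl on C6 should end up cis; the enal enters on the allene face that carries H, anti to CH2SiMe3 on C7, so the (Sa) axis fixes the absolute configuration (1S,2S,6R). Chemoselectivity: no Lewis acid is present, so allylsilane-type SE2′ attack of the C3=C7 bond on the enal (Hosomi–Sakurai path) stays silent, and pressure in place of heat spares the (Z)-enal and the allene. The adduct cannot lose HBr, because C2 has no β-hydrogen (C1 quaternary, C3 sp2) and the aldehyde has no α-hydrogen.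

Step 9
Reactants: 16 (1S,2S,5E,6R)-6-bromo-2-chloro-1-methyl-5-[2-(trimethylsilyl)ethylidene]cyclohex-3-ene-1-carbaldehyde
Product: 17 (E)-N-tosylhydrazone of 16
Conditions: TsNHNH2, THF/EtOH, rt
Reagents that add atoms: p-toluenesulfonyl hydrazide, Cc1ccc(cc1)S(=O)(=O)NN
Why: Simple hydrazone condensation under neutral conditions, safe because the aldehyde has no α-hydrogen and so can neither epimerise nor expel a halide.

Step 10
Reactants: 17 (E)-N-tosylhydrazone of 16
Product: 20 {(2E)-2-[(2R,4S)-2-bromo-4-chloro-3,3-dimethylcyclohex-5-en-1-ylidene]ethyl}trimethylsilane, via N′-alkyl tosylhydrazide 18 (not isolated), via monoalkyldiazene 19 (not isolated)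
Conditions: catecholborane, CHCl3, −10 °C; then NaOAc·3H2O, reflux
Reagents that add atoms: none
Why: Caglioti-type tosylhydrazone reduction in its mild catecholborane/acetate form, in which hydride adds to C=N, acetate-induced loss of sulfinate gives the diazene, and loss of N2 leaves CH3 under near-neutral conditions that should spare the hindered allylic halides and the silane, so C1 stops being a stereocentre.

Step 11
Reactants: 20 {(2E)-2-[(2R,4S)-2-bromo-4-chloro-3,3-dimethylcyclohex-5-en-1-ylidene]ethyl}trimethylsilane
Product: 21 (4S,6R)-6-bromo-4-chloro-1-ethenyl-5,5-dimethylcyclohex-1-ene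
Conditions: CF3CO2H (1.1 equiv), CH2Cl2, −40 °C
Reagents that add atoms: none
Why: Vinylogous SE2′ protodesilylation of a 2,4-pentadienylsilane, in which protonation at the ε-carbon C5 gives a C4–C3–C7 allyl cation that is also β to silicon (protonation at the fully substituted γ-carbon C3 would lack the allyl stabilisation), and loss of silicon moves the double bonds to C3=C4 and C7=C8, makes C5 the ring CH2 and touches no stereocentre.

Step 12
Reactants: 21 (4S,6R)-6-bromo-4-chloro-1-ethenyl-5,5-dimethylcyclohex-1-ene
Product: 22 (2S,3Z,4S,6S)-2-bromo-3-(2-bromoethylidene)-4,6-dichloro-1,1-dimethylcyclohexane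
Conditions: NBS, HCl (1 M in Et2O), CH2Cl2, −78 °C (BrCl formed first); then 21, −78 °C
Reagents that add atoms: N-bromosuccinimide, O=C1CCC(=O)N1Br; hydrogen chloride, Cl
Why: Electrophilic 1,4-bromochlorination of a conjugated diene, in which Br+ takes the unhindered terminus C8 of the s-trans diene (the ring alkene is hindered and deactivated by C2–Br, which sits on the nodal carbon C3 of the resulting C7–C3–C4 allyl cation), the CH2Br group pushes the charge to C4, where chloride should enter on the ring face opposite to C2–Br and C6–Cl to set (4S), and the s-trans geometry is carried into C3=C7 so that C8 ends up cis to C2.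

Compound list
1 | (E)-3-chloroacrylic acid | OC(=O)/C=C/Cl | starting material
2 | bis(trimethylsilyl)acetylene | C[Si](C)(C)C#C[Si](C)(C)C | starting material
3 | (E)-3-chloroacryloyl chloride | Cl/C=C/C(Cl)=O | intermediate
4 | (E)-1-chloro-5-(trimethylsilyl)pent-1-en-4-yn-3-one | Cl/C=C/C(=O)C#C[Si](C)(C)C | intermediate
5 | (1E,3R)-1-chloro-5-(trimethylsilyl)pent-1-en-4-yn-3-ol | Cl/C=C/[C@@H](O)C#C[Si](C)(C)C | intermediate
6 | (1E,3R)-1-chloropent-1-en-4-yn-3-ol | Cl/C=C/[C@@H](O)C#C | intermediate
7 | (1E,3R)-1-chloropent-1-en-4-yn-3-yl methanesulfonate | Cl/C=C/[C@@H](OS(C)(=O)=O)C#C | intermediate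
8 | (trimethylsilyl)methylmagnesium chloride | C[Si](C)(C)C[Mg]Cl | starting material
9 | (trimethylsilyl)methylcopper | C[Si](C)(C)C[Cu] | intermediate
10 | (Sa,5E)-(6-chlorohexa-2,3,5-trien-1-yl)trimethylsilane | Cl/C=C/C([H])=[C@@]=C([H])C[Si](C)(C)C | intermediate
11 | propargyl alcohol | C#CCO | starting material
12 | methylmagnesium bromide | C[Mg]Br | starting material
13 | bromomagnesium (Z)-3-(bromomagnesio)-2-methylprop-2-en-1-olate | Br[Mg]/C=C(/C)CO[Mg]Br | intermediate
14 | (Z)-3-bromo-2-methylprop-2-en-1-ol | Br/C=C(/C)CO | intermediate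
15 | (Z)-3-bromo-2-methylprop-2-enal | Br/C=C(/C)C=O | intermediate
16 | (1S,2S,5E,6R)-6-bromo-2-chloro-1-methyl-5-[2-(trimethylsilyl)ethylidene]cyclohex-3-ene-1-carbaldehyde | C[C@@]1(C=O)[C@H](Br)/C(=C/C[Si](C)(C)C)C=C[C@@H]1Cl | intermediate
17 | (E)-N-tosylhydrazone of 16 | C[C@@]1(/C=N/NS(=O)(=O)c2ccc(C)cc2)[C@H](Br)/C(=C/C[Si](C)(C)C)C=C[C@@H]1Cl | intermediate
18 | N′-alkyl tosylhydrazide (C=N of 17 reduced to CH2–NH) | C[C@@]1(CNNS(=O)(=O)c2ccc(C)cc2)[C@H](Br)/C(=C/C[Si](C)(C)C)C=C[C@@H]1Cl | intermediate
19 | monoalkyldiazene (CH2–N=NH on C1) | C[C@@]1(CN=N)[C@H](Br)/C(=C/C[Si](C)(C)C)C=C[C@@H]1Cl | intermediate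
20 | {(2E)-2-[(2R,4S)-2-bromo-4-chloro-3,3-dimethylcyclohex-5-en-1-ylidene]ethyl}trimethylsilane | CC1(C)[C@H](Br)/C(=C/C[Si](C)(C)C)C=C[C@@H]1Cl | intermediate
21 | (4S,6R)-6-bromo-4-chloro-1-ethenyl-5,5-dimethylcyclohex-1-ene | CC1(C)[C@H](Br)C(C=C)=CC[C@@H]1Cl | intermediate
22 | (2S,3Z,4S,6S)-2-bromo-3-(2-bromoethylidene)-4,6-dichloro-1,1-dimethylcyclohexane | CC1(C)[C@H](Br)/C(=C\CBr)[C@@H](Cl)C[C@@H]1Cl | target

Total step count: 12. Longest linear sequence: 10 steps (steps 1–5 and 8–12).

Steps most likely to fail

Step 8. The cycloaddition of a trisubstituted enal to a chlorine-deactivated diene may be too slow. This would leave room for Z-to-E isomerisation of the dienophile, self-addition of the vinylallene and erosion of the endo preference. The fallback sets out from 15 and comes back at 16; it changes the activating group. Pinnick oxidation (NaClO2, NaH2PO4, 2-methyl-2-butene) of 15 gives (Z)-3-bromo-2-methylacrylic acid F1. Oxalyl chloride turns it into (Z)-3-bromo-2-methylacryloyl chloride F2, a much stronger thermal dienophile. F2 should add to 10 at ambient pressure with the same regio- and stereochemical course to give the acid chloride cycloadduct F3. LiAlH(OtBu)3 at −78 °C then reduces this acid chloride to aldehyde 16.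

Step 12. Chloride may collapse at C7 (1,2-addition), Br+ may attack the ring alkene, or the facial selectivity at C4 may be poor. The fallback sets out from 21 and comes back at 22; it installs the two halogens one at a time. 9-BBN hydroborates only the terminal vinyl group to give the B-alkyl-9-BBN adduct F9. NaBO3·4H2O oxidises it to 2-[(4S,6R)-6-bromo-4-chloro-5,5-dimethylcyclohex-1-en-1-yl]ethanol F10. An Appel reaction (CBr4, PPh3) gives (4S,6R)-6-bromo-1-(2-bromoethyl)-4-chloro-5,5-dimethylcyclohex-1-ene F11. Selenium-catalysed ene-type allylic chlorination (NCS, PhSeCl cat.) then delivers chlorine to C4 on the free ring face and moves the double bond to C3=C7, giving 22.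

Step 5. The allylic and propargylic mesylate may ionise, which would cost enantiopurity. Direct substitution may also compete, and excess copper reagent may racemise the allene. The fallback sets out from 3 and comes back at 10; it delivers hydrogen instead of carbon to C7. N,O-dimethylhydroxylamine hydrochloride and pyridine convert 3 into (E)-3-chloro-N-methoxy-N-methylacrylamide F4. Lithiated 3-(trimethylsilyl)prop-1-yne (Weinreb ketone synthesis) gives (E)-1-chloro-6-(trimethylsilyl)hex-1-en-4-yn-3-one F5. (S)-Alpine-Borane gives (1E,3S)-1-chloro-6-(trimethylsilyl)hex-1-en-4-yn-3-ol F6. The Myers allene synthesis (2-nitrobenzenesulfonyl hydrazide, PPh3, DEAD, THF, −15 °C to rt) then proceeds by Mitsunobu inversion to the (R)-N-alkyl-N-(2-nitrobenzenesulfonyl)hydrazine F7. Loss of sulfinic acid gives the (R)-propargylic diazene F8, and suprafacial retro-ene loss of N2 gives 10.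

Further compounds
F1 | step 8 | (Z)-3-bromo-2-methylacrylic acid | Br/C=C(/C)C(O)=O
F2 | step 8 | (Z)-3-bromo-2-methylacryloyl chloride | Br/C=C(/C)C(Cl)=O
F3 | step 8 | (1R,2S,5E,6R)-6-bromo-2-chloro-1-methyl-5-[2-(trimethylsilyl)ethylidene]cyclohex-3-ene-1-carbonyl chloride | C[C@@]1(C(Cl)=O)[C@H](Br)/C(=C/C[Si](C)(C)C)C=C[C@@H]1Cl
F4 | step 5 | (E)-3-chloro-N-methoxy-N-methylacrylamide | Cl/C=C/C(=O)N(C)OC
F5 | step 5 | (E)-1-chloro-6-(trimethylsilyl)hex-1-en-4-yn-3-one | Cl/C=C/C(=O)C#CC[Si](C)(C)C
F6 | step 5 | (1E,3S)-1-chloro-6-(trimethylsilyl)hex-1-en-4-yn-3-ol | Cl/C=C/[C@H](O)C#CC[Si](C)(C)C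
F7 | step 5 | (R)-N-alkyl-N-(2-nitrobenzenesulfonyl)hydrazine | Cl/C=C/[C@@H](N(N)S(=O)(=O)c1ccccc1[N+](=O)[O-])C#CC[Si](C)(C)C
F8 | step 5 | (R)-propargylic diazene | Cl/C=C/[C@@H](N=N)C#CC[Si](C)(C)C
F9 | step 12 | B-alkyl-9-BBN adduct of 21 | CC1(C)[C@H](Br)C(CCB2C3CCCC2CCC3)=CC[C@@H]1Cl
F10 | step 12 | 2-[(4S,6R)-6-bromo-4-chloro-5,5-dimethylcyclohex-1-en-1-yl]ethanol | CC1(C)[C@H](Br)C(CCO)=CC[C@@H]1Cl
F11 | step 12 | (4S,6R)-6-bromo-1-(2-bromoethyl)-4-chloro-5,5-dimethylcyclohex-1-ene | CC1(C)[C@H](Br)C(CCBr)=CC[C@@H]1Cl
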